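**Assumption:** the SMILES is read as the (2S,4S,6S,1′S) isomer, i.e. a 2,6-trans oxane with the 4-OH cis to the aryl group, and 3-ethoxycyclobutan-1-one and methyl (2S)-oxirane-2-carboxylate are taken as catalogue compounds.

## Retrosynthetic overview

1. Target ⇒ its tris-O-benzyl ether (global hydrogenolysis last).
2. C2–aryl bond ⇒ 2-ethoxyoxan-4-ol + bis(4-benzyloxy-3-methoxyphenyl)zinc; axial attack on the oxocarbenium ion sets 2,6-trans/2,4-cis.
3. C4–OH ⇒ 2-ethoxyoxan-4-one, by equatorial hydride delivery.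
4. Oxane ring (the only ring built; both arenes are bought) ⇒ ring expansion of 3-ethoxycyclobutan-1-one by insertion of the C=O of (S)-2-benzyloxy-3-(4-benzyloxyphenyl)propanal into its C2–C3 bond under chelation control (sets C6).
5. Aldehyde ⇒ 4-bromophenol + methyl (S)-glycidate (C1′ comes from the epoxide); arylzinc ⇒ catechol (O-methylation, para-bromination).

## Route

Step 1
Reactants: 1 catechol
Product: 2 guaiacol (2-methoxyphenol)
Conditions: MeI (0.9 equiv), K2CO3, acetone, reflux (1 in excess)
Reagents that add atoms: iodomethane (CI)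
Why: Williamson mono-O-methylation, with excess catechol holding back the dimethyl ether; no stereocentre.

Step 2
Reactants: 2 guaiacol
Product: 4 1-(benzyloxy)-4-bromo-2-methoxybenzene, via 4-bromo-2-methoxyphenol 3 (not isolated)
Conditions: NBS, MeCN, 0 °C; then K2CO3, BnBr (2.2 equiv), 60 °C
Reagents that add atoms: N-bromosuccinimide (O=C1CCC(=O)N1Br); benzyl bromide (BrCc1ccccc1)
Why: Electrophilic aromatic bromination goes para to the free OH (the stronger director), and the phenol is then capped in the same flask by Williamson benzylation.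

Step 3
Reactants: 5 4-bromophenol
Product: 6 1-(benzyloxy)-4-bromobenzene
Conditions: BnBr, K2CO3, acetone, reflux
Reagents that add atoms: benzyl bromide (BrCc1ccccc1)
Why: Williamson etherification masks the acidic phenol so that the Grignard reagent can be formed.

Step 4
Reactants: 6 1-(benzyloxy)-4-bromobenzene; 7 methyl (2S)-oxirane-2-carboxylate
Product: 9 methyl (2S)-3-[4-(benzyloxy)phenyl]-2-hydroxypropanoate, via [4-(benzyloxy)phenyl]magnesium bromide 8 (not isolated)
Conditions: Mg, THF; then CuI (10 mol%), 7, −40 → −20 °C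
Reagents that add atoms: none
Why: Copper-catalysed Grignard opening of the epoxide at the unsubstituted C3 (SN2) leaves the C2–O bond untouched, so the (S) centre of 7 becomes C1′ of the target with retention, while the ester survives at low temperature.

Step 5
Reactants: 9 methyl (2S)-3-[4-(benzyloxy)phenyl]-2-hydroxypropanoate
Product: 10 methyl (2S)-2-(benzyloxy)-3-[4-(benzyloxy)phenyl]propanoate
Conditions: BnBr, Ag2O, CH2Cl2, rt, dark
Reagents that add atoms: benzyl bromide (BrCc1ccccc1)
Why: Ag2O-promoted O-benzylation (Williamson type) works without strong base, so the α-centre does not enolise, and it installs the chelating ether needed in step 7.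

Step 6
Reactants: 10 methyl (2S)-2-(benzyloxy)-3-[4-(benzyloxy)phenyl]propanoate
Product: 11 (2S)-2-(benzyloxy)-3-[4-(benzyloxy)phenyl]propanal
Conditions: i-Bu2AlH (1.05 equiv), CH2Cl2, −78 °C; used crude
Reagents that add atoms: none
Why: Partial ester reduction stops at the chelated aluminium hemiacetal at −78 °C and releases the α-benzyloxy aldehyde on work-up, which is used at once to avoid epimerisation.

Step 7
Reactants: 11 (2S)-2-(benzyloxy)-3-[4-(benzyloxy)phenyl]propanal; 12 3-ethoxycyclobutan-1-one
Product: 13 (6S)-6-[(1S)-1-(benzyloxy)-2-[4-(benzyloxy)phenyl]ethyl]-2-ethoxyoxan-4-one (anomeric mixture)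
Conditions: SnCl4 (2.1 equiv; 11 pre-complexed with the first equivalent), CH2Cl2, −78 → −45 °C; Et3N quench
Reagents that add atoms: none
Why: Proposed new method: the first equivalent of SnCl4 locks 11 as the five-membered Cram chelate through its α-benzyloxy group and the second ionises the donor–acceptor C2–C3 bond of 12 to a tin enolate/ethoxy-oxocarbenium zwitterion, whose enolate carbon adds to the chelated C=O anti to the CH2Ar group (1,2-syn, C6 = S) before the tin alkoxide closes on the oxocarbenium carbon, so the aldehyde C=O is inserted stepwise into the four-membered ring (non-pericyclic ring expansion, four to six atoms); the closest known reaction types are the BF3·OEt2-promoted insertion of simple aldehydes into 3-alkoxycyclobutanones and SnCl4 chelation-controlled Mukaiyama aldol additions, whereas chelation-relayed 1,2-induction from an α-alkoxy aldehyde in this ring expansion has not been shown.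

Step 8
Reactants: 13 (6S)-6-[(1S)-1-(benzyloxy)-2-[4-(benzyloxy)phenyl]ethyl]-2-ethoxyoxan-4-one
Product: 14 (4R,6S)-6-[(1S)-1-(benzyloxy)-2-[4-(benzyloxy)phenyl]ethyl]-2-ethoxyoxan-4-ol (anomeric mixture)
Conditions: LiBH(s-Bu)3, THF, −78 °C
Reagents that add atoms: none
Why: The bulky borohydride attacks the oxan-4-one from the equatorial direction and gives the axial C4 alcohol, trans to the equatorial C6 side chain (substrate-controlled ketone reduction; this is the C4 configuration of the target).

Step 9
Reactants: 14 (4R,6S)-6-[(1S)-1-(benzyloxy)-2-[4-(benzyloxy)phenyl]ethyl]-2-ethoxyoxan-4-ol; 4 1-(benzyloxy)-4-bromo-2-methoxybenzene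
Product: 19 (2S,4S,6S)-2-[4-(benzyloxy)-3-methoxyphenyl]-6-[(1S)-1-(benzyloxy)-2-[4-(benzyloxy)phenyl]ethyl]oxan-4-ol, via arylmagnesium bromide 15 (not isolated), via diarylzinc 16 (not isolated), via O-trimethylsilyl acetal 17 (not isolated), via O-trimethylsilyl C-aryl oxane 18 (not isolated)
Conditions: 4, Mg, THF, then ZnBr2 (0.5 equiv), solvent switch to toluene; 14, (Me3Si)2NH, cat. Me3SiOTf, CH2Cl2, rt, evaporate; combine, Me3SiOTf (1.3 equiv), −78 → −30 °C, Et3N quench; K2CO3, MeOH, 0 °C
Reagents that add atoms: none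
Why: Me3SiOTf ionises the acetal to the oxan-2-ylium ion, whose half-chair holds the C6 side chain pseudo-equatorial and the C4–OSiMe3 group pseudo-axial, and the arylzinc adds through its ipso carbon along the axial trajectory on the face anti to the side chain, giving the 2,6-trans/2,4-cis C-aryl ether (C2 = S) in a C-glycosylation-type substitution via an oxocarbenium ion.

Step 10
Reactants: 19 (2S,4S,6S)-2-[4-(benzyloxy)-3-methoxyphenyl]-6-[(1S)-1-(benzyloxy)-2-[4-(benzyloxy)phenyl]ethyl]oxan-4-ol
Product: 20 (2S,4S,6S)-2-(4-hydroxy-3-methoxyphenyl)-6-[(1S)-1-hydroxy-2-(4-hydroxyphenyl)ethyl]oxan-4-ol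
Conditions: H2 (1 atm), 10% Pd/C, EtOAc–MeOH, rt
Reagents that add atoms: none
Why: Catalytic hydrogenolysis removes the three O-benzyl groups under neutral conditions without touching any stereocentre (O-debenzylation).

## Compound list

1 | catechol (benzene-1,2-diol) | Oc1ccccc1O | starting material
2 | guaiacol (2-methoxyphenol) | COc1ccccc1O | intermediate
3 | 4-bromo-2-methoxyphenol | COc1cc(Br)ccc1O | intermediate
4 | 1-(benzyloxy)-4-bromo-2-methoxybenzene | COc1cc(Br)ccc1OCc1ccccc1 | intermediate
5 | 4-bromophenol | Oc1ccc(Br)cc1 | starting material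
6 | 1-(benzyloxy)-4-bromobenzene | Brc1ccc(OCc2ccccc2)cc1 | intermediate
7 | methyl (2S)-oxirane-2-carboxylate | COC(=O)[C@@H]1CO1 | starting material
8 | [4-(benzyloxy)phenyl]magnesium bromide | Br[Mg]c1ccc(OCc2ccccc2)cc1 | intermediate
9 | methyl (2S)-3-[4-(benzyloxy)phenyl]-2-hydroxypropanoate | COC(=O)[C@@H](O)Cc1ccc(OCc2ccccc2)cc1 | intermediate
10 | methyl (2S)-2-(benzyloxy)-3-[4-(benzyloxy)phenyl]propanoate | COC(=O)[C@@H](OCc1ccccc1)Cc1ccc(OCc2ccccc2)cc1 | intermediate
11 | (2S)-2-(benzyloxy)-3-[4-(benzyloxy)phenyl]propanal | O=C[C@@H](OCc1ccccc1)Cc1ccc(OCc2ccccc2)cc1 | intermediate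
12 | 3-ethoxycyclobutan-1-one | CCOC1CC(=O)C1 | starting material
13 | (6S)-6-[(1S)-1-(benzyloxy)-2-[4-(benzyloxy)phenyl]ethyl]-2-ethoxyoxan-4-one (anomeric mixture) | CCOC1CC(=O)C[C@@H]([C@@H](OCc2ccccc2)Cc2ccc(OCc3ccccc3)cc2)O1 | intermediate
14 | (4R,6S)-6-[(1S)-1-(benzyloxy)-2-[4-(benzyloxy)phenyl]ethyl]-2-ethoxyoxan-4-ol (anomeric mixture) | CCOC1C[C@H](O)C[C@@H]([C@@H](OCc2ccccc2)Cc2ccc(OCc3ccccc3)cc2)O1 | intermediate
15 | [4-(benzyloxy)-3-methoxyphenyl]magnesium bromide | COc1cc([Mg]Br)ccc1OCc1ccccc1 | intermediate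
16 | bis[4-(benzyloxy)-3-methoxyphenyl]zinc | COc1cc([Zn]c2ccc(OCc3ccccc3)c(OC)c2)ccc1OCc1ccccc1 | intermediate
17 | {[(4R,6S)-6-[(1S)-1-(benzyloxy)-2-[4-(benzyloxy)phenyl]ethyl]-2-ethoxyoxan-4-yl]oxy}trimethylsilane | CCOC1C[C@H](O[Si](C)(C)C)C[C@@H]([C@@H](OCc2ccccc2)Cc2ccc(OCc3ccccc3)cc2)O1 | intermediate
18 | {[(2S,4S,6S)-2-[4-(benzyloxy)-3-methoxyphenyl]-6-[(1S)-1-(benzyloxy)-2-[4-(benzyloxy)phenyl]ethyl]oxan-4-yl]oxy}trimethylsilane | COc1cc([C@@H]2C[C@H](O[Si](C)(C)C)C[C@@H]([C@@H](OCc3ccccc3)Cc3ccc(OCc4ccccc4)cc3)O2)ccc1OCc1ccccc1 | intermediate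
19 | (2S,4S,6S)-2-[4-(benzyloxy)-3-methoxyphenyl]-6-[(1S)-1-(benzyloxy)-2-[4-(benzyloxy)phenyl]ethyl]oxan-4-ol | COc1cc([C@@H]2C[C@H](O)C[C@@H]([C@@H](OCc3ccccc3)Cc3ccc(OCc4ccccc4)cc3)O2)ccc1OCc1ccccc1 | intermediate
20 | (2S,4S,6S)-2-(4-hydroxy-3-methoxyphenyl)-6-[(1S)-1-hydroxy-2-(4-hydroxyphenyl)ethyl]oxan-4-ol | COc1cc([C@@H]2C[C@H](O)C[C@@H]([C@@H](O)Cc3ccc(O)cc3)O2)ccc1O | target

## Step count and risks

Total: 10 steps. Longest linear sequence: 8 steps (5 → 20, steps 3–10); the two-step arene branch (1 → 4) joins at step 9.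

**Step 7 (new ring expansion).** The risks are Felkin-type or unselective addition and loss of ethanol to the dihydropyranone. The fallback uses known chemistry, sets out from 11 and comes back at 13, and builds the same ring by a stepwise aldol and acetalisation instead of the ring expansion. The silyl enol ether of commercial 4,4-dimethoxybutan-2-one, trimethyl[(4,4-dimethoxybut-1-en-2-yl)oxy]silane F1 (made with LiN(i-Pr)2 and Me3SiCl), is added to 11 under MgBr2·OEt2 chelation control (Mukaiyama aldol, 1,2-syn). This gives (5S,6S)-6-(benzyloxy)-7-[4-(benzyloxy)phenyl]-5-hydroxy-1,1-dimethoxyheptan-3-one F2. Pyridinium p-toluenesulfonate in ethanol then cyclises F2 with acetal exchange to 13.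

**Step 9 (C-arylation).** The risks are sluggish aryl transfer and Me3SiOTf-induced ionisation of the electron-rich benzylic ether of the product, which would drift to the 2,6-cis isomer. The fallback sets out from 14 and comes back at 19, and changes the anomeric leaving group so that no silyl triflate is needed. Benzenesulfinic acid and CaCl2 in CH2Cl2 convert 14 into the anomeric sulfone (4R,6S)-2-(benzenesulfonyl)-6-[(1S)-1-(benzyloxy)-2-[4-(benzyloxy)phenyl]ethyl]oxan-4-ol F3. Excess 16 in THF at rt, with ZnBr2 as the only Lewis acid, then displaces the sulfone through the same oxocarbenium ion (a known 2,6-trans-selective arylation of 2-sulfonyl cyclic ethers) to give 19.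

**Step 10 (hydrogenolysis).** The risk is cleavage of the ring C2–O bond, which is a p-hydroxybenzylic ether once the aryl benzyl group has gone. The fallback sets out from 19 and comes back at 20, and replaces surface hydrogenolysis by single-electron debenzylation with lithium 4,4′-di-tert-butylbiphenylide in THF at −78 °C. The aryl benzyl ethers cleave first through the radical anions of the unsubstituted benzyl rings, and the resulting phenoxide rings are too electron-rich to accept an electron, which shields the ring C–O bond. New compounds on this path: none F0.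

## Further compounds

F1 | step 7 | trimethyl[(4,4-dimethoxybut-1-en-2-yl)oxy]silane | COC(OC)CC(=C)O[Si](C)(C)C
F2 | step 7 | (5S,6S)-6-(benzyloxy)-7-[4-(benzyloxy)phenyl]-5-hydroxy-1,1-dimethoxyheptan-3-one | COC(OC)CC(=O)C[C@@H]([C@@H](OCc1ccccc1)Cc1ccc(OCc2ccccc2)cc1)O
F3 | step 9 | (4R,6S)-2-(benzenesulfonyl)-6-[(1S)-1-(benzyloxy)-2-[4-(benzyloxy)phenyl]ethyl]oxan-4-ol | O=S(=O)(c1ccccc1)C1C[C@H](O)C[C@@H]([C@@H](OCc2ccccc2)Cc2ccc(OCc3ccccc3)cc2)O1
F0 | step 10 | none | none
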